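## Retrosynthetic overview

1. Target ⇒ its saturated ring A ketone by a last-step α,β-dehydrogenation; the isofraxidin ether is carried from the first step.
2. Both carbocycles ⇒ one cascade from an acyclic (2Z,6E)-dienyl aryl ether. The α-carbon of the C10 ketone, made electrophilic as a tertiary α-keto carbenium (enolonium) ion, is joined to the nucleophilic 6,7-alkene. Ring A (ketone ring) closes first, ring B (cyclohexene) second, and a chiral counter-anion sets all three stereocentres.
3. Geometry logic: the 6E alkene gives the trans ring fusion; the 2Z alkene puts CH2OAr axial, trans to the angular methyl, as the target requires (hence nerol, not geraniol).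
4. Cation precursor ⇒ trichloroacetimidate of a tertiary α-ketol ⇒ alkylation of the dianion of 3-hydroxy-3-methylbutan-2-one with an E-allylic bromide.
5. Bromide ⇒ allylic oxidation and bromination of isofraxidin neryl ether ⇒ isofraxidin + nerol.

The catalyst of step 6 is defined as the enantiomer that gives the (1S,4aS,8aR) series.

Numbering used below: acyclic intermediates are numbered from the OCH2 carbon (C1); the decalin is numbered as in the names (C1 bears CH2OAr, C4a and C8a are the fusion carbons).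

## Route

Step 1
Reactants: 1 isofraxidin (7-hydroxy-6,8-dimethoxy-2H-chromen-2-one); 2 nerol ((2Z)-3,7-dimethylocta-2,6-dien-1-ol)
Product: 3 isofraxidin neryl ether (7-{[(2Z)-3,7-dimethylocta-2,6-dien-1-yl]oxy}-6,8-dimethoxy-2H-chromen-2-one)
Conditions: PPh3, DIAD (diisopropyl azodicarboxylate), THF, 0 °C to rt
Reagents that add atoms: none
Why: Mitsunobu etherification, in which the acidic phenol displaces the alkoxyphosphonium of the primary allylic alcohol by SN2, so the 2Z geometry of nerol is carried over unchanged.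

Step 2
Reactants: 3 isofraxidin neryl ether
Product: 4 E-allylic alcohol (7-{[(2Z,6E)-8-hydroxy-3,7-dimethylocta-2,6-dien-1-yl]oxy}-6,8-dimethoxy-2H-chromen-2-one)
Conditions: SeO2 (0.3 equiv), t-BuOOH (3 equiv), CH2Cl2, 0 °C to rt
Reagents that add atoms: selenium dioxide O=[Se]=O; tert-butyl hydroperoxide CC(C)(C)OO
Why: Catalytic SeO2 allylic oxidation (ene reaction then 2,3-sigmatropic shift) attacks the E-methyl of the electron-richer terminal alkene and gives the E-allylic alcohol, while the 2,3-alkene is deactivated by its allylic aryloxy group.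

Step 3
Reactants: 4 E-allylic alcohol
Product: 5 allylic bromide (7-{[(2Z,6E)-8-bromo-3,7-dimethylocta-2,6-dien-1-yl]oxy}-6,8-dimethoxy-2H-chromen-2-one)
Conditions: CBr4, PPh3, CH2Cl2, −20 to 0 °C
Reagents that add atoms: carbon tetrabromide BrC(Br)(Br)Br
Why: Appel bromination replaces the primary allylic hydroxyl by SN2 under neutral conditions, without allylic transposition or loss of alkene geometry.

Step 4
Reactants: 5 allylic bromide; 6 3-hydroxy-3-methylbutan-2-one
Product: 8 tertiary α-ketol (7-{[(2Z,6E)-11-hydroxy-3,7,11-trimethyl-10-oxododeca-2,6-dien-1-yl]oxy}-6,8-dimethoxy-2H-chromen-2-one), via dilithium dianion 7 (not isolated)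
Conditions: 6 (1.5 equiv), LiN(iPr)2 (3.0 equiv), THF, −78 to −30 °C; then 5, DMPU, −78 to −40 °C; AcOH quench
Reagents that add atoms: none
Why: Enolate alkylation, in which 6 has only one enolisable carbon, so its alkoxide–enolate dianion is C-alkylated by the reactive primary allylic bromide and the oxygen-bearing quaternary carbon ends up next to the ketone without protecting groups; the low temperature is meant to spare the coumarin lactone.

Step 5
Reactants: 8 tertiary α-ketol
Product: 9 trichloroacetimidate (7-{[(2Z,6E)-3,7,11-trimethyl-10-oxo-11-[(2,2,2-trichloroethanimidoyl)oxy]dodeca-2,6-dien-1-yl]oxy}-6,8-dimethoxy-2H-chromen-2-one)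
Conditions: Cl3CCN (3 equiv), 1,8-diazabicyclo[5.4.0]undec-7-ene (DBU, 0.1 equiv), CH2Cl2, 0 °C
Reagents that add atoms: trichloroacetonitrile ClC(Cl)(Cl)C#N
Why: Base-catalysed addition of the fairly acidic tertiary hydroxyl to the nitrile (imidate formation) gives a leaving group that departs only after N-protonation, and the neighbouring carbonyl slows spontaneous ionisation so that 9 can be isolated.

Step 6
Reactants: 9 trichloroacetimidate
Product: 11 bicyclic ketone (7-{[(1S,4aS,8aR)-2,5,5,8a-tetramethyl-6-oxo-1,4,4a,5,6,7,8,8a-octahydronaphthalen-1-yl]methoxy}-6,8-dimethoxy-2H-chromen-2-one), via enolonium cation 10 (not isolated)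
Conditions: chiral IDPi acid HN[P(=NSO2CF3)(O2R*)]2 with O2R* = 3,3'-bis[3,5-bis(trifluoromethyl)phenyl]-1,1'-binaphthalene-2,2'-diolate (5 mol %, the enantiomer that furnishes the (1S,4aS,8aR) product), (CF3)3COH/CH2Cl2 1:3, 4 Å molecular sieves, −40 to −20 °C
Reagents that add atoms: none
Why: Proposed new method: the chiral acid protonates the imidate nitrogen (by far the most basic site), trichloroacetamide leaves with π-assistance, and the tertiary α-keto carbenium ion 10 (the α-carbon of a ketone acting as electrophile) bonds C11 to C6 of the 6,7-alkene inside the confined chiral ion pair; the chair–chair cascade then bonds C7 to C2 and ends by loss of a proton from C4 to the catalyst anion, the 6E alkene giving the trans fusion, the 2Z alkene placing CH2OAr axial, and the anion choosing between the two mirror-image folds so that C1, C4a and C8a are set together; the closest known reaction types are solvolytic α-keto cation formation from tertiary α-keto sulfonates, acid-triggered ionisation of trichloroacetimidates, oxyallyl-cation-initiated cation–olefin cascades, and imidodiphosphorimidate-catalysed enantioselective polyene cyclisation in fluorinated alcohols.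

Step 7
Reactants: 11 bicyclic ketone
Product: 12 target (7-{[(1S,4aS,8aR)-2,5,5,8a-tetramethyl-6-oxo-1,4,4a,5,6,8a-hexahydronaphthalen-1-yl]methoxy}-6,8-dimethoxy-2H-chromen-2-one)
Conditions: IBX (2-iodoxybenzoic acid, 2.5 equiv), 4-methoxypyridine N-oxide (2.5 equiv), DMSO, 25–40 °C
Reagents that add atoms: none
Why: IBX dehydrogenation of a ketone through its enol can only go toward C7 because C5 is quaternary, so the 7,8-enone forms regiospecifically, and no stereocentre is α to the carbonyl or otherwise touched.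

## Compound list

1 | isofraxidin (7-hydroxy-6,8-dimethoxy-2H-chromen-2-one) | COc1cc2ccc(=O)oc2c(OC)c1O | starting material
2 | nerol ((2Z)-3,7-dimethylocta-2,6-dien-1-ol) | CC(C)=CCC/C(C)=C\CO | starting material
3 | 7-{[(2Z)-3,7-dimethylocta-2,6-dien-1-yl]oxy}-6,8-dimethoxy-2H-chromen-2-one | COc1cc2ccc(=O)oc2c(OC)c1OC/C=C(C)\CCC=C(C)C | intermediate
4 | 7-{[(2Z,6E)-8-hydroxy-3,7-dimethylocta-2,6-dien-1-yl]oxy}-6,8-dimethoxy-2H-chromen-2-one | COc1cc2ccc(=O)oc2c(OC)c1OC/C=C(C)\CC/C=C(C)/CO | intermediate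
5 | 7-{[(2Z,6E)-8-bromo-3,7-dimethylocta-2,6-dien-1-yl]oxy}-6,8-dimethoxy-2H-chromen-2-one | COc1cc2ccc(=O)oc2c(OC)c1OC/C=C(C)\CC/C=C(C)/CBr | intermediate
6 | 3-hydroxy-3-methylbutan-2-one | CC(=O)C(C)(C)O | starting material
7 | dilithium dianion of 6 (lithium 3-methyl-3-(lithiooxy)but-1-en-2-olate) | C=C(O[Li])C(C)(C)O[Li] | intermediate
8 | 7-{[(2Z,6E)-11-hydroxy-3,7,11-trimethyl-10-oxododeca-2,6-dien-1-yl]oxy}-6,8-dimethoxy-2H-chromen-2-one | COc1cc2ccc(=O)oc2c(OC)c1OC/C=C(C)\CC/C=C(C)/CCC(=O)C(C)(C)O | intermediate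
9 | 7-{[(2Z,6E)-3,7,11-trimethyl-10-oxo-11-[(2,2,2-trichloroethanimidoyl)oxy]dodeca-2,6-dien-1-yl]oxy}-6,8-dimethoxy-2H-chromen-2-one | COc1cc2ccc(=O)oc2c(OC)c1OC/C=C(C)\CC/C=C(C)/CCC(=O)C(C)(C)OC(=N)C(Cl)(Cl)Cl | intermediate
10 | enolonium ion, the tertiary α-keto carbenium ion (6E,10Z)-12-[(6,8-dimethoxy-2-oxo-2H-chromen-7-yl)oxy]-2,6,10-trimethyl-3-oxododeca-6,10-dien-2-ylium, paired with the catalyst anion | COc1cc2ccc(=O)oc2c(OC)c1OC/C=C(C)\CC/C=C(C)/CCC(=O)[C+](C)C | intermediate
11 | 7-{[(1S,4aS,8aR)-2,5,5,8a-tetramethyl-6-oxo-1,4,4a,5,6,7,8,8a-octahydronaphthalen-1-yl]methoxy}-6,8-dimethoxy-2H-chromen-2-one | COc1cc2ccc(=O)oc2c(OC)c1OC[C@H]1C(C)=CC[C@@H]2C(C)(C)C(=O)CC[C@]21C | intermediate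
12 | 7-{[(1S,4aS,8aR)-2,5,5,8a-tetramethyl-6-oxo-1,4,4a,5,6,8a-hexahydronaphthalen-1-yl]methoxy}-6,8-dimethoxy-2H-chromen-2-one | COc1cc2ccc(=O)oc2c(OC)c1OC[C@H]1C(C)=CC[C@@H]2C(C)(C)C(=O)C=C[C@]21C | target

## Step count and risks

Total step count: 7. Longest linear sequence: 7 steps (from 1 or 2 to 12).

Most likely to fail, in this order:

**Step 6.** The enantioselectivity is untested. Loss of a methyl proton from 10 can give the isopropenyl ketone. Some exocyclic-methylene isomer of 11 may form and would be removed on AgNO3-impregnated silica. The allylic aryl ether could ionise once the imidate is consumed.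

Fallback: set out from 8 and reduce its ketone with catecholborane and the (R)-2-methyl-CBS-oxazaborolidine catalyst ((3aR)-1-methyl-3,3-diphenyltetrahydro-1H,3H-pyrrolo[1,2-c][1,3,2]oxazaborole) to the (10S)-diol F1. Treat this with MsCl/pyridine to give the secondary mesylate F2, and close it in the same flask with K2CO3/MeOH, with inversion, to the (R)-epoxide F3. Cyclise F3 with MeAlCl2 in CH2Cl2 at −78 °C; this is an epoxide-initiated cation–olefin bicyclisation in which the epoxide stereocentre dictates the fold, and it gives the hydroxy decalin F4. Oxidise F4 with Dess–Martin periodinane to come back to the route at 11.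

**Step 4.** The dianion may attack the coumarin lactone or add to its enoate, and some dialkylation is possible.

Fallback: set out from nerol 2 and silylate it (TBSCl, imidazole) to neryl silyl ether F5. Oxidise with SeO2/t-BuOOH to the E-allylic alcohol F6 and brominate (CBr4, PPh3) to the bromide F7. Alkylate dianion 7 with F7 to the silyl-protected ketol F8, and remove the silyl group with Bu4NF to the keto diol F9. Couple the primary allylic hydroxyl of F9 with isofraxidin 1 under the conditions of step 1 (the tertiary hydroxyl does not react) to come back to the route at 8.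

**Step 5.** The hindered imidate may cyclise onto the ketone, rearrange, or lose trichloroacetamide on handling.

Fallback: set out from 8 and dehydrate it with Burgess reagent (methyl N-(triethylammoniosulfonyl)carbamate) to the isopropenyl ketone F10. Add Et3SiH in the 1,4-sense with RhCl(PPh3)3 to give the fully substituted triethylsilyl enol ether F11. Treat F11 at −78 °C with BF3·OEt2 and the diacetoxy-λ3-iodane made from C2-symmetric 2,2'-[(2-iodo-1,3-phenylene)bis(oxy)]bis[N-(2,4,6-trimethylphenyl)propanamide] (whichever enantiomer gives the drawn configuration of 11). The oxygen-bound iodane enolate is again an enolonium equivalent; the 6,7-alkene attacks its α-carbon and the same cascade follows, coming back to the route at 11.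

## Further compounds

F1 | step 6 | 7-{[(2Z,6E,10S)-10,11-dihydroxy-3,7,11-trimethyldodeca-2,6-dien-1-yl]oxy}-6,8-dimethoxy-2H-chromen-2-one | COc1cc2ccc(=O)oc2c(OC)c1OC/C=C(C)\CC/C=C(C)/CC[C@H](O)C(C)(C)O
F2 | step 6 | (3S,6E,10Z)-12-[(6,8-dimethoxy-2-oxo-2H-chromen-7-yl)oxy]-2-hydroxy-2,6,10-trimethyldodeca-6,10-dien-3-yl methanesulfonate | COc1cc2ccc(=O)oc2c(OC)c1OC/C=C(C)\CC/C=C(C)/CC[C@H](OS(C)(=O)=O)C(C)(C)O
F3 | step 6 | 7-({(2Z,6E)-9-[(2R)-3,3-dimethyloxiran-2-yl]-3,7-dimethylnona-2,6-dien-1-yl}oxy)-6,8-dimethoxy-2H-chromen-2-one | COc1cc2ccc(=O)oc2c(OC)c1OC/C=C(C)\CC/C=C(C)/CC[C@H]1OC1(C)C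
F4 | step 6 | 7-{[(1S,4aS,6R,8aR)-6-hydroxy-2,5,5,8a-tetramethyl-1,4,4a,5,6,7,8,8a-octahydronaphthalen-1-yl]methoxy}-6,8-dimethoxy-2H-chromen-2-one | COc1cc2ccc(=O)oc2c(OC)c1OC[C@H]1C(C)=CC[C@@H]2C(C)(C)[C@H](O)CC[C@]21C
F5 | step 4 | tert-butyl{[(2Z)-3,7-dimethylocta-2,6-dien-1-yl]oxy}dimethylsilane | CC(C)=CCC/C(C)=C\CO[Si](C)(C)C(C)(C)C
F6 | step 4 | (2E,6Z)-8-{[tert-butyl(dimethyl)silyl]oxy}-2,6-dimethylocta-2,6-dien-1-ol | OC/C(C)=C/CC/C(C)=C\CO[Si](C)(C)C(C)(C)C
F7 | step 4 | {[(2Z,6E)-8-bromo-3,7-dimethylocta-2,6-dien-1-yl]oxy}(tert-butyl)dimethylsilane | BrC/C(C)=C/CC/C(C)=C\CO[Si](C)(C)C(C)(C)C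
F8 | step 4 | (6E,10Z)-12-{[tert-butyl(dimethyl)silyl]oxy}-2-hydroxy-2,6,10-trimethyldodeca-6,10-dien-3-one | CC(C)(O)C(=O)CC/C(C)=C/CC/C(C)=C\CO[Si](C)(C)C(C)(C)C
F9 | step 4 | (6E,10Z)-2,12-dihydroxy-2,6,10-trimethyldodeca-6,10-dien-3-one | CC(C)(O)C(=O)CC/C(C)=C/CC/C(C)=C\CO
F10 | step 5 | 7-{[(2Z,6E)-3,7,11-trimethyl-10-oxododeca-2,6,11-trien-1-yl]oxy}-6,8-dimethoxy-2H-chromen-2-one | COc1cc2ccc(=O)oc2c(OC)c1OC/C=C(C)\CC/C=C(C)/CCC(=O)C(C)=C
F11 | step 5 | 7-{[(2Z,6E)-3,7,11-trimethyl-10-[(triethylsilyl)oxy]dodeca-2,6,10-trien-1-yl]oxy}-6,8-dimethoxy-2H-chromen-2-one | COc1cc2ccc(=O)oc2c(OC)c1OC/C=C(C)\CC/C=C(C)/CCC(O[Si](CC)(CC)CC)=C(C)C
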